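**Plan**

1. Locants are those of the azulene core of the target: C3 (carbinol with isopropyl), C3a (ring-fusion CH), C4 (acyloxy carbon), C6 (methyl-bearing alkene carbon), C8 (allylic carbinol), C8a (quaternary carbon). "Face A" is the face of H-3a, "face B" that of the 8a-methyl group.
2. Retrosynthesis: the anisoate C–O bond is cut first. The C8 hydroxyl and the C6=C7 alkene come from a C7=C8 alkene by ene transposition, and the C4 hydroxyl from a ketone. The bicycle is then cut in one event at C3a–C8a and C6–C7, which opens both rings to one chain.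
3. Enabling feature: C8 carries oxygen and lies between C7 and the quaternary C8a, so C7–C8–C8a is a 2-oxyallyl cation. C3a–C4(O)–C5–C6(Me) is a 2-oxydiene, and C1–C2–C3 of the cyclopentane is a three-atom tether, so an intramolecular (4+3) cycloaddition closes both rings.
4. Forward: ozonolysis of (S)-terpinen-4-ol supplies C8a with its methyl, C1, C2, C3 (OH, isopropyl), C3a and C4 in one piece. The aldehyde (C4) is extended to the (E)-propenyl ketone and locked with the C3 hydroxyl as a cyclic silylene dienol ether; the methyl ketone (C8a) takes up 1-ethoxyvinyllithium (C8, C7).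
5. Step 6 forms the cyclopentane and the cycloheptene together. The C8 carbonyl, the silylene ring and the C6 stereocentre are helpers that are removed afterwards (enol triflate reduction, fluoride, ene reaction).
6. Stereochemistry: C3 from terpinen-4-ol; C3a from the dioxasiline ring and C8a from the extended cycloaddition geometry (step 6); C4 by hydroxyl-directed hydride delivery (step 10); C8 by a suprafacial ene reaction that uses H-6 set in step 6 (step 12).

Key step: step 6

Remark: (S)-(+)-terpinen-4-ol is taken to be available in high enantiomeric purity; it is the only source of chirality in the route.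

**Step 1**
Reactants: 1 (S)-(+)-terpinen-4-ol
Product: 3 (3S)-3-hydroxy-6-oxo-3-(propan-2-yl)heptanal, via ozonide 2 (not isolated)
Conditions: O3, CH2Cl2, −78 °C; then Me2S, −78 °C to rt; used crude
Reagents that add atoms: ozone, [O-][O+]=O
Why: Ozonolysis with reductive work-up cleaves the only alkene to the methyl ketone (later C8a) and the aldehyde (later C4) and leaves the tertiary carbinol stereocentre untouched.

**Step 2**
Reactants: 3 (3S)-3-hydroxy-6-oxo-3-(propan-2-yl)heptanal; 4 (E)-1-bromoprop-1-ene
Product: 5 (5S,8E)-5,7-dihydroxy-5-(propan-2-yl)dec-8-en-2-one (both C7 epimers)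
Conditions: CrCl2 (4 equiv), NiCl2 (1 mol %), DMF, rt
Reagents that add atoms: none
Why: The Nozaki–Hiyama–Kishi reaction adds the alkenylchromium reagent to the aldehyde and not to the ketone, tolerates the free hydroxyl and keeps the E geometry; the new carbinol centre is oxidised in step 3, so its configuration does not matter.

**Step 3**
Reactants: 5 (5S,8E)-5,7-dihydroxy-5-(propan-2-yl)dec-8-en-2-one
Product: 6 (5S,8E)-5-hydroxy-5-(propan-2-yl)dec-8-ene-2,7-dione
Conditions: MnO2, CH2Cl2, rt
Reagents that add atoms: none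
Why: MnO2 oxidises only the allylic secondary alcohol and, being neutral, spares the retro-aldol-prone tertiary β-hydroxy ketone.

**Step 4**
Reactants: 6 (5S,8E)-5-hydroxy-5-(propan-2-yl)dec-8-ene-2,7-dione
Product: 7 4-[(4R)-2,2-di-tert-butyl-4-(propan-2-yl)-6-[(1E)-prop-1-enyl]-4H-1,3,2-dioxasilin-4-yl]butan-2-one
Conditions: tBu2Si(OTf)2 (1.05 equiv), Et3N (3 equiv), CH2Cl2, 0 °C to rt
Reagents that add atoms: di-tert-butylsilyl bis(trifluoromethanesulfonate), CC(C)(C)[Si](OS(=O)(=O)C(F)(F)F)(OS(=O)(=O)C(F)(F)F)C(C)(C)C
Why: Silylation of the tertiary hydroxyl is followed by intramolecular O-silylation of the neighbouring enone carbonyl through a six-membered ring and deprotonation of the C3a methylene by Et3N (soft enolisation). The ring fixes the enol ether geometry with C3 in the outside position of the diene, while the remote methyl ketone would need a seven-membered ring.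

**Step 5**
Reactants: 7 the dioxasiline methyl ketone; 8 ethyl vinyl ether
Product: 10 5-[(4R)-2,2-di-tert-butyl-4-(propan-2-yl)-6-[(1E)-prop-1-enyl]-4H-1,3,2-dioxasilin-4-yl]-2-ethoxy-3-methylpent-1-en-3-ol (both C3 epimers), via 1-ethoxyvinyllithium 9 (not isolated)
Conditions: 8, tBuLi, THF, −78 to 0 °C; then 7, THF, −78 °C; aq. NaHCO3 work-up
Reagents that add atoms: none
Why: 1,2-Addition of the acyl-anion equivalent 1-ethoxyvinyllithium to the methyl ketone brings in C8 and C7; the hindered silyl dienol ether is not electrophilic, and the new carbinol centre becomes a planar cation in step 6.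

**Step 6**
Reactants: 10 the tertiary 2-ethoxyallylic alcohol
Product: 13 tricyclic ketone (8-oxo-hexahydroazulene with the 3-O and 4-O bridged by tBu2Si as a C4=C5 enol ether; trans ring fusion; H-6 on face A), via allyl cation 11 (not isolated), via ethyl enol ether 12 (not isolated)
Conditions: Tf2O (1.1 equiv), 2,6-lutidine (3 equiv), CH2Cl2, −78 °C; then pH 4 aqueous acetate buffer, THF, 0 °C
Reagents that add atoms: water, O
Why: Triflation of the tertiary hydroxyl and loss of triflate give the 2-ethoxyallyl cation 11 (C7–C8–C8a), which adds across the termini C3a and C6 of the tethered silyloxydiene in an asynchronous (4+3) cycloaddition with C8a–C3a bonding ahead of C7–C6; proton loss gives enol ether 12 and mild hydrolysis gives ketone 13. The closest known reaction type is the intramolecular (4+3) cycloaddition of 2-alkoxyallyl cations with dienes held by a three-atom tether, which gives bicyclo[5.3.0]decenones. The cyclopentane closes by 5-exo attack of the diene terminus C3a on the tertiary cation terminus C8a across the C1–C2 tether, and the cycloheptene closes when the other allyl terminus C7 bonds to the distal diene terminus C6 (7-endo with respect to the diene). C3a is controlled by the dioxasiline ring, because the tether leaves C3 on one face of the planar diene, so C8a must bond on that face and O-3 and C4 end up cis on the new cyclopentane; C8a is controlled by the extended (chair-like) approach, in which the ethoxyallyl unit lies on the H-3a side away from the dioxasiline ring and its tert-butyl groups and so gives the trans ring fusion; C6 follows from suprafacial addition to the (E)-propenyl terminus, which puts H-6 cis to H-3a. The step needs (4+3) over (3+2) periselectivity and bonding of the tertiary terminus to C3a; the second is fixed by the tether length, and the first is favoured because closure at C4 from the trans-disposed intermediate would build a trans-fused bicyclo[3.3.0]octane.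

**Step 7**
Reactants: 13 tricyclic ketone
Product: 14 enol triflate of 13 (C7=C8–OTf)
Conditions: KN(SiMe3)2, PhNTf2, THF, −78 °C
Reagents that add atoms: N-phenylbis(trifluoromethanesulfonimide), O=S(=O)(N(c1ccccc1)S(=O)(=O)C(F)(F)F)C(F)(F)F
Why: The ketone can enolise only toward C7 because C8a is quaternary, and O-triflation of the potassium enolate gives a single enol triflate.

**Step 8**
Reactants: 14 enol triflate
Product: 15 tricyclic diene (C7=C8 alkene, silylene enol ether retained)
Conditions: Pd(OAc)2 (5 mol %), PPh3, Bu3N, HCO2H, DMF, 60 °C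
Reagents that add atoms: none
Why: In this palladium-catalysed formate reduction of an enol triflate, zerovalent palladium inserts into the C–OTf bond, formate delivers hydride with loss of CO2, and reductive elimination leaves the cis C7=C8 alkene, which removes the C8 oxygen helper.

**Step 9**
Reactants: 15 tricyclic diene
Product: 16 (3R,3aR,6S,8aR)-3-hydroxy-6,8a-dimethyl-3-(propan-2-yl)-1,2,3,3a,5,6-hexahydroazulen-4(8aH)-one
Conditions: HF·pyridine, pyridine, THF, 0 °C
Reagents that add atoms: none
Why: Fluoride cleaves both Si–O bonds of the temporary ring, and the freed enol tautomerises to the C4 ketone by protonation at C5 without creating a stereocentre; pyridine buffering avoids epimerisation at C3a and retro-aldol opening.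

**Step 10**
Reactants: 16 the β-hydroxy ketone
Product: 17 (3R,3aS,4S,6S,8aR)-6,8a-dimethyl-3-(propan-2-yl)-1,2,3,3a,4,5,6,8a-octahydroazulene-3,4-diol
Conditions: Me4NBH(OAc)3, AcOH/MeCN (1:1), −25 °C
Reagents that add atoms: none
Why: In the Evans–Saksena reduction the C3 hydroxyl exchanges onto boron and hydride is delivered within a six-membered transition state to the face of the C4 carbonyl that bears O-3, giving the anti-1,3-diol with the C4 hydroxyl on face A.

**Step 11**
Reactants: 17 the diol; 18 4-methoxybenzoyl chloride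
Product: 19 [(3R,3aS,4S,6S,8aR)-3-hydroxy-6,8a-dimethyl-3-(propan-2-yl)-1,2,3,3a,4,5,6,8a-octahydroazulen-4-yl] 4-methoxybenzoate
Conditions: Et3N, DMAP (cat.), CH2Cl2, 0 °C to rt
Reagents that add atoms: none
Why: DMAP-catalysed acylation takes place at the secondary C4 hydroxyl, while the hindered tertiary C3 hydroxyl does not react.

**Step 12**
Reactants: 19 the anisoate
Product: 21 [(3R,3aS,4S,8R,8aS)-3,8-dihydroxy-6,8a-dimethyl-3-(propan-2-yl)-1,2,3,3a,4,5,8,8a-octahydroazulen-4-yl] 4-methoxybenzoate (target), via allylic hydroperoxide 20 (not isolated)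
Conditions: O2, tetraphenylporphyrin (cat.), visible light, CH2Cl2, 0 °C; then PPh3, rt
Reagents that add atoms: dioxygen, O=O
Why: In the Schenck ene reaction singlet oxygen attacks the C7=C8 alkene on face A (away from the angular methyl), bonds to C8 and removes the only allylic hydrogen, H-6, on the same face, which shifts the alkene to C6=C7 and sets the C8 oxygen on face A; C8a has no hydrogen, so no other regiochemistry is possible, and PPh3 reduces the hydroperoxide with retention.

**Compound list**

1 | (S)-(+)-terpinen-4-ol | CC1=CC[C@](O)(C(C)C)CC1 | starting material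
2 | ozonide of 1 (1,2,4-trioxolane across the former alkene, diastereomer mixture) | CC12CC[C@@](O)(C(C)C)CC(OO1)O2 | intermediate
3 | (3S)-3-hydroxy-6-oxo-3-(propan-2-yl)heptanal | CC(=O)CC[C@@](O)(C(C)C)CC=O | intermediate
4 | (E)-1-bromoprop-1-ene | C/C=C/Br | starting material
5 | (5S,8E)-5,7-dihydroxy-5-(propan-2-yl)dec-8-en-2-one (both C7 epimers) | CC(=O)CC[C@@](O)(C(C)C)CC(O)/C=C/C | intermediate
6 | (5S,8E)-5-hydroxy-5-(propan-2-yl)dec-8-ene-2,7-dione | CC(=O)CC[C@@](O)(C(C)C)CC(=O)/C=C/C | intermediate
7 | 4-[(4R)-2,2-di-tert-butyl-4-(propan-2-yl)-6-[(1E)-prop-1-enyl]-4H-1,3,2-dioxasilin-4-yl]butan-2-one | CC(=O)CC[C@@]1(C(C)C)C=C(/C=C/C)O[Si](C(C)(C)C)(C(C)(C)C)O1 | intermediate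
8 | ethyl vinyl ether | C=COCC | starting material
9 | 1-ethoxyvinyllithium | [Li]C(=C)OCC | intermediate
10 | 5-[(4R)-2,2-di-tert-butyl-4-(propan-2-yl)-6-[(1E)-prop-1-enyl]-4H-1,3,2-dioxasilin-4-yl]-2-ethoxy-3-methylpent-1-en-3-ol (both C3 epimers) | C=C(OCC)C(C)(O)CC[C@@]1(C(C)C)C=C(/C=C/C)O[Si](C(C)(C)C)(C(C)(C)C)O1 | intermediate
11 | 2-ethoxyallyl cation derived from 10 (cationic centre at the methyl-bearing carbon, later C8a) | C=C(OCC)[C+](C)CC[C@@]1(C(C)C)C=C(/C=C/C)O[Si](C(C)(C)C)(C(C)(C)C)O1 | intermediate
12 | (4+3) adduct as its C7=C8 ethyl enol ether (trans ring fusion, H-6 on face A, silylene bridge O-3/O-4) | C2(O[Si](C(C)(C)C)(C(C)(C)C)O4)=C[C@H](C)C=C(OCC)[C@@]3(C)CC[C@@]4(C(C)C)[C@H]23 | intermediate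
13 | tricyclic C8 ketone (trans ring fusion, H-3a and H-6 on face A, 8a-methyl on face B, isopropyl on face A, silylene bridge O-3/O-4 with C4=C5 enol ether) | C2(O[Si](C(C)(C)C)(C(C)(C)C)O4)=C[C@H](C)CC(=O)[C@@]3(C)CC[C@@]4(C(C)C)[C@H]23 | intermediate
14 | C7=C8 enol triflate of 13 | C2(O[Si](C(C)(C)C)(C(C)(C)C)O4)=C[C@H](C)C=C(OS(=O)(=O)C(F)(F)F)[C@@]3(C)CC[C@@]4(C(C)C)[C@H]23 | intermediate
15 | tricyclic diene (C7=C8 alkene and C4=C5 silylene enol ether) | C2(O[Si](C(C)(C)C)(C(C)(C)C)O4)=C[C@H](C)C=C[C@@]3(C)CC[C@@]4(C(C)C)[C@H]23 | intermediate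
16 | (3R,3aR,6S,8aR)-3-hydroxy-6,8a-dimethyl-3-(propan-2-yl)-1,2,3,3a,5,6-hexahydroazulen-4(8aH)-one | O=C2C[C@H](C)C=C[C@@]3(C)CC[C@@](O)(C(C)C)[C@H]23 | intermediate
17 | (3R,3aS,4S,6S,8aR)-6,8a-dimethyl-3-(propan-2-yl)-1,2,3,3a,4,5,6,8a-octahydroazulene-3,4-diol | O[C@H]2C[C@H](C)C=C[C@@]3(C)CC[C@@](O)(C(C)C)[C@H]23 | intermediate
18 | 4-methoxybenzoyl chloride | COc1ccc(C(Cl)=O)cc1 | starting material
19 | [(3R,3aS,4S,6S,8aR)-3-hydroxy-6,8a-dimethyl-3-(propan-2-yl)-1,2,3,3a,4,5,6,8a-octahydroazulen-4-yl] 4-methoxybenzoate | COc1ccc(C(=O)O[C@H]2C[C@H](C)C=C[C@@]3(C)CC[C@@](O)(C(C)C)[C@H]23)cc1 | intermediate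
20 | C8 hydroperoxide of the target skeleton (OOH on face A, C6=C7 alkene) | COc1ccc(C(=O)O[C@H]2CC(C)=C[C@@H](OO)[C@@]3(C)CC[C@@](O)(C(C)C)[C@H]23)cc1 | intermediate
21 | [(3R,3aS,4S,8R,8aS)-3,8-dihydroxy-6,8a-dimethyl-3-(propan-2-yl)-1,2,3,3a,4,5,8,8a-octahydroazulen-4-yl] 4-methoxybenzoate | COc1ccc(C(=O)O[C@H]2CC(C)=C[C@@H](O)[C@@]3(C)CC[C@@](O)(C(C)C)[C@H]23)cc1 | target

Total step count: 12. Longest linear sequence: 12 steps (from 1).

**Steps most likely to fail**

1. Step 6. After the first C–C bond the intermediate may close at C4 in a (3+2) sense, the cation may lose a proton to a 2-ethoxydiene before it is captured, or the compact approach may compete and erode the trans ring fusion. Fallback, setting out from 7 and rejoining at 13: the oxyallyl unit is generated under basic instead of cationic conditions. 1,1-Dichloroethyllithium (CH3CHCl2, LiN(iPr)2, THF, −95 °C) adds to the methyl ketone of 7 to give the dichloro carbinol F1. Warming its lithium alkoxide closes the chloro-oxirane, which rearranges to the tertiary α-chloro methyl ketone F2. Et3N in CF3CH2OH then releases the neutral, less electrophilic 2-oxidoallyl cation from F2, and its (4+3) cycloaddition to the same dioxasiline diene gives ketone 13 without an enol ether stage.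

2. Step 4. The hindered tertiary hydroxyl may silylate incompletely, the β-hydroxy ketone may undergo retro-aldol cleavage under the amine base, or enolisation may go toward the propenyl methyl or engage the remote methyl ketone. Fallback, setting out from 6 and rejoining at 16: the two oxygens are silylated separately. Et3SiOTf and Et3N convert 6 into the bis(triethylsilyl) compound F3 (tertiary silyl ether plus (Z)-dienol silyl ether). The chemistry of steps 5 to 8 is then run on this open series, in which C3a is controlled by allylic strain (the silyloxy group, not the isopropyl group, eclipses the enol ether). This gives the 2-ethoxyallylic alcohol F4, the bicyclic ketone F5, the enol triflate F6 and the diene F7; HF·pyridine removes both silyl groups from F7 and gives 16.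

3. Step 12. The ene reaction of the cis-disubstituted alkene may be slow because its single allylic hydrogen must align with the π system, and long irradiation may degrade the material. Fallback, setting out from 17 and rejoining at 21: before acylation the alkene of 17 is epoxidised on face A (mCPBA, NaHCO3, CH2Cl2) to the epoxide F8. LiNEt2 (Et2O, reflux) removes H-6 syn to the epoxide oxygen and gives the triol F9 with the C6=C7 alkene and the C8 hydroxyl on face A. The less hindered C4 hydroxyl of F9 is then acylated selectively with 18 (1 equiv, Et3N, DMAP cat., CH2Cl2, −20 °C) to give 21.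

**Further compounds**

F1 | step 6 | 2,2-dichloro-5-[(4R)-2,2-di-tert-butyl-4-(propan-2-yl)-6-[(1E)-prop-1-enyl]-4H-1,3,2-dioxasilin-4-yl]-3-methylpentan-3-ol (both C3 epimers) | CC(Cl)(Cl)C(C)(O)CC[C@@]1(C(C)C)C=C(/C=C/C)O[Si](C(C)(C)C)(C(C)(C)C)O1
F2 | step 6 | 3-chloro-5-[(4R)-2,2-di-tert-butyl-4-(propan-2-yl)-6-[(1E)-prop-1-enyl]-4H-1,3,2-dioxasilin-4-yl]-3-methylpentan-2-one (both C3 epimers) | CC(=O)C(C)(Cl)CC[C@@]1(C(C)C)C=C(/C=C/C)O[Si](C(C)(C)C)(C(C)(C)C)O1
F3 | step 4 | (5R,6Z,8E)-5-(propan-2-yl)-5,7-bis(triethylsilyloxy)deca-6,8-dien-2-one | CC(=O)CC[C@@](O[Si](CC)(CC)CC)(C(C)C)/C=C(\O[Si](CC)(CC)CC)/C=C/C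
F4 | step 4 | (6R,7Z,9E)-2-ethoxy-3-methyl-6-(propan-2-yl)-6,8-bis(triethylsilyloxy)undeca-1,7,9-trien-3-ol (both C3 epimers) | C=C(OCC)C(C)(O)CC[C@@](O[Si](CC)(CC)CC)(C(C)C)/C=C(\O[Si](CC)(CC)CC)/C=C/C
F5 | step 4 | bicyclic C8 ketone with 3-O-triethylsilyl ether and C4=C5 triethylsilyl enol ether (trans ring fusion, H-6 on face A) | C2(O[Si](CC)(CC)CC)=C[C@H](C)CC(=O)[C@@]3(C)CC[C@@](O[Si](CC)(CC)CC)(C(C)C)[C@H]23
F6 | step 4 | C7=C8 enol triflate of F5 | C2(O[Si](CC)(CC)CC)=C[C@H](C)C=C(OS(=O)(=O)C(F)(F)F)[C@@]3(C)CC[C@@](O[Si](CC)(CC)CC)(C(C)C)[C@H]23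
F7 | step 4 | bicyclic diene with 3-O-triethylsilyl ether and C4=C5 triethylsilyl enol ether | C2(O[Si](CC)(CC)CC)=C[C@H](C)C=C[C@@]3(C)CC[C@@](O[Si](CC)(CC)CC)(C(C)C)[C@H]23
F8 | step 12 | 7,8-epoxide of 17 with the epoxide oxygen on face A | O[C@H]2C[C@H](C)[C@H]4O[C@H]4[C@@]3(C)CC[C@@](O)(C(C)C)[C@H]23
F9 | step 12 | (3R,3aS,4S,8R,8aS)-6,8a-dimethyl-3-(propan-2-yl)-1,2,3,3a,4,5,8,8a-octahydroazulene-3,4,8-triol | O[C@H]2CC(C)=C[C@@H](O)[C@@]3(C)CC[C@@](O)(C(C)C)[C@H]23
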